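How much does the rate of making product rise in the flask, at 5.0% conversion of the starting material, when we charge more free catalyst?

| flask | starting material | reagent | free catalyst | remark |
|---|---|---|---|---|
| spring | 0.090 M | 0.072 M | 0.90 mM | run made earlier |
| dawn | 0.090 M | 0.16 M | 0.90 mM | run made earlier |
| flask | 0.090 M | 0.108 M | 0.90 mM |  |

| run | time / h | product / % | starting material / % |
|---|---|---|---|
| spring | 1.00 | 4 | 96 |
| spring | 2.00 | 11 | 87 |
| spring | 5.00 | 23 | 78 |
| spring | 12.0 | 53 | 41 |
| dawn | 1.50 | 4 | 97 |
| dawn | 4.00 | 14 | 83 |
| dawn | 8.00 | 25 | 76 |
| dawn | 12.0 | 39 | 64 |

(scatter of a reading: 2 percentage points)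

1. factor on the rate of making product when 5.0% of the starting material are converted if free catalyst is charged twice over
2. factor on the rate when 5.0% of the starting material are converted if free catalyst is charged at 10 mM instead

- the earlier runs were read with a standard deviation of 2 percentage points
- no earlier run changes the charge of free catalyst; that part of a forecast is a guess

Does reagent help or hurt? After 12.0 h the spring run reads 53% product and the dawn run 39%, on 2.22 times the reagent, so the read order in reagent is −0.384. In these two runs more reagent goes with less product.

Does that bend the order in catalyst? These runs cannot say, since both carry the same catalyst charge. We therefore start from the charge multiple: 2 for doubling and 11.1 for 10 mM.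

Is the catalyst still turning over at the look, the moment of 5.0% conversion? The flask's load, catalyst as a fraction of the starting material charged, is 1.00%. We carry the turns at the look, the conversion over that load, 5.00 for the flask. Doubling gives 2.50 turns, but 10 mM gives 0.450, under one turn. So we commit to 2 for doubling and to a factor below 11.1 at 10 mM.

The forecast gives 1.85 (1.4 to 2.15) and 8.5 (3.5 to 12): “I shade the estimates down and keep the ranges wide.” Its doubling factor lies below ours.

The simulation gives 2.01 and 9.77, both within the forecast's tolerance.

    starting material + catalyst intermediate A → catalyst intermediate B (k = 0.0860 L mol⁻¹ s⁻¹)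
    reagent + free catalyst → catalyst intermediate A (k = 0.510 L mol⁻¹ s⁻¹)
    catalyst intermediate B → free catalyst + product (k = 0.00380 s⁻¹)
    reagent + catalyst intermediate A ⇌ idle complex, settled at all times (K = 34.0 L mol⁻¹)

In the flask the order in reagent at the look is −0.53; take away the pairing of reagent with catalyst intermediate A to the idle complex, an off-cycle form, and it becomes 0.047. Each idle complex holds one catalyst, and at 1.50 h the flask's idle complex stands at 53.0% of the catalyst charged. With 2.50 turns at the look, doubling the flask's catalyst gives 2.01. The 10 mM flask reaches the look at 0.450 turns, and its factor is 9.77, below the charge multiple of 11.1.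

(The earlier runs and the new flask are calculated for substances that don't exist; the scatter is artificial.)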